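**Plan**
- Cuts in the target (ring numbered O1, C2 aryl, C3 CH2OH, C4 aroyl, C5): C2–C3 (carbenoid C–H insertion), O1–C2 (benzyl ether formation) and C4–C(=O)Ar (aldol). C5, C4, C3 and the CH2OH carbon come from one succinate unit.
- Enabling feature: C2 is a benzylic ether carbon five atoms from C3 (C3–C4–C5–O1–C2), and the C3 and C4 branches (future CH2OH and aroyl) can be tied as a gamma-lactone carrying a diazo group at C3.
- Forward order: an Evans succinate aldol with lactonisation makes the trans lactone (ring 1); acid reduction, O-benzylation and diazo transfer arm it; the rhodium carbenoid insertion closes the tetrahydrofuran (ring 2) cis-fused to the lactone; LiAlH4 then opens ring 1.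
- Stereochemistry: the oxazolidinone sets both lactone centres. The lactone beta-centre dictates the cis fusion (C3), and the insertion transition state places the new aryl endo (C2, cis to C3). C4 is turned trans by base equilibration once the carbinol is an aryl ketone.

Key step: step 8

Remark: Ar = 3,4,5-trimethoxyphenyl; the oxazolidinone, the acid chloride, the aldehyde and the benzyl alcohol used as starting materials are taken as commercial. In the furo[3,4-c]furan-1-one numbering of the bicyclic lactone, the new aryl-bearing carbon is C6, next to bridgehead C6a, which carries the lactone carbonyl.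

**Step 1**
Reactants: 1 (S)-4-benzyl-1,3-oxazolidin-2-one; 2 methyl 4-chloro-4-oxobutanoate
Product: 3 methyl 4-[(4S)-4-benzyl-2-oxo-1,3-oxazolidin-3-yl]-4-oxobutanoate
Conditions: n-BuLi, THF, −78 °C; then 2, −78 to 0 °C
Reagents that add atoms: none
Why: N-acylation of the lithiated oxazolidinone by the acid chloride (imide formation) is fast at low temperature and leaves the methyl ester untouched.

**Step 2**
Reactants: 3 methyl 4-[(4S)-4-benzyl-2-oxo-1,3-oxazolidin-3-yl]-4-oxobutanoate; 4 3,4,5-trimethoxybenzaldehyde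
Product: 6 (4S)-4-benzyl-3-{[(2S,3S)-5-oxo-2-(3,4,5-trimethoxyphenyl)oxolan-3-yl]carbonyl}-1,3-oxazolidin-2-one, via syn-aldol hydroxy ester 5 (not isolated)
Conditions: Bu2BOTf, i-Pr2NEt, CH2Cl2, 0 °C; 4, −78 to 0 °C; pH 7 buffer, MeOH, 30% H2O2, 0 °C; then TsOH (cat.), CH2Cl2, rt
Reagents that add atoms: none
Why: Evans syn aldol, in which soft enolisation occurs only at the imide alpha-CH2 to give the Z boron enolate, which adds to the aldehyde through a Zimmerman–Traxler chair on the face away from the benzyl group and sets both centres (S,S); the syn aldolate then lactonises onto the methyl ester, which makes the 4,5-trans gamma-lactone.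

**Step 3**
Reactants: 6 (4S)-4-benzyl-3-{[(2S,3S)-5-oxo-2-(3,4,5-trimethoxyphenyl)oxolan-3-yl]carbonyl}-1,3-oxazolidin-2-one
Product: 7 (2S,3S)-5-oxo-2-(3,4,5-trimethoxyphenyl)oxolane-3-carboxylic acid
Conditions: LiOH, 30% H2O2, THF/H2O (3:1), 0 °C; Na2SO3 (aq); then 1 M HCl to pH 2
Reagents that add atoms: hydrogen peroxide (as LiOOH), OO
Why: Hydroperoxide cleavage of the imide (Evans LiOOH hydrolysis) attacks the exocyclic carbonyl selectively, any lactone opened by hydroxide recloses on acidification, and neither stereocentre is touched.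

**Step 4**
Reactants: 7 (2S,3S)-5-oxo-2-(3,4,5-trimethoxyphenyl)oxolane-3-carboxylic acid
Product: 8 (4R,5S)-4-(hydroxymethyl)-5-(3,4,5-trimethoxyphenyl)oxolan-2-one
Conditions: BH3·SMe2, THF, 0 °C to rt; MeOH
Reagents that add atoms: none
Why: Chemoselective borane reduction of a carboxylic acid, which proceeds through the acyloxyborane far faster than reduction of the lactone and involves no base, so the hydroxymethyl lactone should not rearrange by acyl migration.

**Step 5**
Reactants: 9 3,4,5-trimethoxybenzyl alcohol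
Product: 10 3,4,5-trimethoxybenzyl 2,2,2-trichloroacetimidate
Conditions: Cl3CCN, DBU (cat.), CH2Cl2, 0 °C
Reagents that add atoms: trichloroacetonitrile, N#CC(Cl)(Cl)Cl
Why: Base-catalysed addition of an alcohol to trichloroacetonitrile (trichloroacetimidate formation) is general for benzylic alcohols; the crude imidate is used directly.

**Step 6**
Reactants: 8 (4R,5S)-4-(hydroxymethyl)-5-(3,4,5-trimethoxyphenyl)oxolan-2-one; 10 3,4,5-trimethoxybenzyl 2,2,2-trichloroacetimidate
Product: 11 (4R,5S)-4-{[(3,4,5-trimethoxybenzyl)oxy]methyl}-5-(3,4,5-trimethoxyphenyl)oxolan-2-one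
Conditions: 10 (1.5 equiv), TfOH (cat.), CH2Cl2, 0 °C
Reagents that add atoms: none
Why: Acid-catalysed O-benzylation with a trichloroacetimidate transfers the well-stabilised trimethoxybenzyl cation to the primary alcohol under non-basic conditions, which avoids the base-induced translactonisation that a Williamson etherification would risk.

**Step 7**
Reactants: 11 (4R,5S)-4-{[(3,4,5-trimethoxybenzyl)oxy]methyl}-5-(3,4,5-trimethoxyphenyl)oxolan-2-one
Product: 13 (4R,5S)-3-diazo-4-{[(3,4,5-trimethoxybenzyl)oxy]methyl}-5-(3,4,5-trimethoxyphenyl)oxolan-2-one, via alpha-trifluoroacetyl lactone 12 (not isolated)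
Conditions: LiN(SiMe3)2, THF, −78 °C; CF3CO2CH2CF3; then MeSO2N3, Et3N, H2O, MeCN, rt
Reagents that add atoms: methanesulfonyl azide, CS(=O)(=O)N=[N+]=[N-]; 2,2,2-trifluoroethyl trifluoroacetate, O=C(OCC(F)(F)F)C(F)(F)F (its CF3CO group stays only in 12)
Why: Danheiser detrifluoroacetylative diazo transfer, in which Claisen-type trifluoroacetylation of the lactone lithium enolate activates C3 and the sulfonyl azide then delivers N2 while the trifluoroacetyl group leaves as the N-acyl sulfonamide; the two existing centres are not enolisable.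

**Step 8**
Reactants: 13 (4R,5S)-3-diazo-4-{[(3,4,5-trimethoxybenzyl)oxy]methyl}-5-(3,4,5-trimethoxyphenyl)oxolan-2-one
Product: 14 (3S,3aR,6R,6aS)-3,6-bis(3,4,5-trimethoxyphenyl)tetrahydro-1H,3H-furo[3,4-c]furan-1-one (cis-fused; 3-aryl exo; 6-aryl endo)
Conditions: Rh2(OAc)4 (2 mol%), CH2Cl2, rt, slow addition of 13
Reagents that add atoms: none
Why: Rh2(OAc)4 takes N2 out of 13 and leaves an electrophilic rhodium carbenoid on the lactone alpha-carbon, which inserts through a concerted, hydride-transfer-like three-centre transition state into the benzylic C–H bond of the ether arm; this is the established dirhodium carboxylate 1,5 C–H insertion of alpha-diazo-gamma-butyrolactones into benzyl ethers that gives furofuranones. The tetrahydrofuran ring closes by C–C bond formation between the carbenoid carbon and the ether carbon five atoms away (1,5-insertion to a five-membered ring), and no other activated C–H bond is within reach. Bridgehead C6a is controlled by the tether: the ether arm sits on one face of the lactone at C3a (set in step 2), so the new ring can only be cis-fused. The benzylic centre C6 is controlled in the insertion transition state, where the aryl group turns away from the bulky dirhodium tetraacetate unit on the carbenoid carbon and lies under the lactone, which leaves it endo, cis to the carbonyl branch, as the 2,3-cis relation of the target requires. The step needs chemoselectivity for insertion over 1,2-hydride migration to the butenolide and over carbene dimerisation, and endo selectivity at C6; the first is secured by the doubly activated C–H bond (alpha to oxygen, electron-rich benzylic) and by slow addition at high dilution, the second by the rigid lactone template.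

**Step 9**
Reactants: 14 (3S,3aR,6R,6aS)-3,6-bis(3,4,5-trimethoxyphenyl)tetrahydro-1H,3H-furo[3,4-c]furan-1-one
Product: 15 {(2R,3R,4R)-4-[(S)-hydroxy(3,4,5-trimethoxyphenyl)methyl]-2-(3,4,5-trimethoxyphenyl)oxolan-3-yl}methanol (all-cis diol)
Conditions: LiAlH4, THF, 0 °C
Reagents that add atoms: none
Why: Hydride reduction of a lactone to the diol turns the carbonyl into the C3 CH2OH and frees the benzylic carbinol on the C4 branch without touching a stereocentre.

**Step 10**
Reactants: 15 {(2R,3R,4R)-4-[(S)-hydroxy(3,4,5-trimethoxyphenyl)methyl]-2-(3,4,5-trimethoxyphenyl)oxolan-3-yl}methanol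
Product: 16 (2R,3R,4R)-3-{[(tert-butyldimethylsilyl)oxy]methyl}-4-[(S)-hydroxy(3,4,5-trimethoxyphenyl)methyl]-2-(3,4,5-trimethoxyphenyl)oxolane
Conditions: TBSCl (1.05 equiv), imidazole, CH2Cl2, 0 °C
Reagents that add atoms: tert-butyldimethylsilyl chloride, CC(C)(C)[Si](C)(C)Cl
Why: Selective silylation of a primary alcohol in the presence of a hindered secondary benzylic one; the silyl ether later keeps the primary oxygen from forming a hemiketal with the ketone.

**Step 11**
Reactants: 16 (2R,3R,4R)-3-{[(tert-butyldimethylsilyl)oxy]methyl}-4-[(S)-hydroxy(3,4,5-trimethoxyphenyl)methyl]-2-(3,4,5-trimethoxyphenyl)oxolane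
Product: 17 (2R,3R,4R)-3-{[(tert-butyldimethylsilyl)oxy]methyl}-4-(3,4,5-trimethoxybenzoyl)-2-(3,4,5-trimethoxyphenyl)oxolane (all-cis ketone)
Conditions: Dess–Martin periodinane, CH2Cl2, rt
Reagents that add atoms: none
Why: Dess–Martin oxidation of the secondary benzylic alcohol to the aryl ketone runs under near-neutral conditions that spare the silyl ether and the benzylic ether at C2.

**Step 12**
Reactants: 17 (2R,3R,4R)-3-{[(tert-butyldimethylsilyl)oxy]methyl}-4-(3,4,5-trimethoxybenzoyl)-2-(3,4,5-trimethoxyphenyl)oxolane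
Product: 18 (2R,3R,4S)-3-{[(tert-butyldimethylsilyl)oxy]methyl}-4-(3,4,5-trimethoxybenzoyl)-2-(3,4,5-trimethoxyphenyl)oxolane (2,3-cis; 3,4-trans)
Conditions: DBU (0.3 equiv), toluene, rt
Reagents that add atoms: none
Why: Base-mediated thermodynamic epimerisation through the ketone enolate, in which only C4 is enolisable and moving the aroyl group trans to the C3 branch relieves the all-cis strain; loss of the ring oxygen from the enolate would be the reverse of a 5-endo-trig closure and should be slow, and an aprotic, non-nucleophilic base leaves no nucleophile to add should any enone form.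

**Step 13**
Reactants: 18 (2R,3R,4S)-3-{[(tert-butyldimethylsilyl)oxy]methyl}-4-(3,4,5-trimethoxybenzoyl)-2-(3,4,5-trimethoxyphenyl)oxolane
Product: 19 [(2R,3R,4S)-4-(3,4,5-trimethoxybenzoyl)-2-(3,4,5-trimethoxyphenyl)oxolan-3-yl]methanol (CNP0148560.2)
Conditions: Bu4NF, AcOH (1:1), THF, 0 °C to rt
Reagents that add atoms: none
Why: Fluoride desilylation, buffered with acetic acid so that the beta-alkoxy ketone is not exposed to strong base; C4 is already at its thermodynamic configuration and the trans keto alcohol cannot close to a hemiketal.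

**Compound list**
1 | (S)-4-benzyl-1,3-oxazolidin-2-one | O=C1N[C@@H](Cc2ccccc2)CO1 | starting material
2 | methyl 4-chloro-4-oxobutanoate | COC(=O)CCC(Cl)=O | starting material
3 | methyl 4-[(4S)-4-benzyl-2-oxo-1,3-oxazolidin-3-yl]-4-oxobutanoate | COC(=O)CCC(=O)N1[C@@H](Cc2ccccc2)COC1=O | intermediate
4 | 3,4,5-trimethoxybenzaldehyde | COc1cc(C=O)cc(OC)c1OC | starting material
5 | methyl (3S)-3-[(S)-hydroxy(3,4,5-trimethoxyphenyl)methyl]-4-[(4S)-4-benzyl-2-oxo-1,3-oxazolidin-3-yl]-4-oxobutanoate (syn-aldol hydroxy ester; not isolated) | COC(=O)C[C@H](C(=O)N1[C@@H](Cc2ccccc2)COC1=O)[C@H](O)c1cc(OC)c(OC)c(OC)c1 | intermediate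
6 | (4S)-4-benzyl-3-{[(2S,3S)-5-oxo-2-(3,4,5-trimethoxyphenyl)oxolan-3-yl]carbonyl}-1,3-oxazolidin-2-one | O=C1O[C@H](c2cc(OC)c(OC)c(OC)c2)[C@@H](C(=O)N2[C@@H](Cc3ccccc3)COC2=O)C1 | intermediate
7 | (2S,3S)-5-oxo-2-(3,4,5-trimethoxyphenyl)oxolane-3-carboxylic acid | O=C1O[C@H](c2cc(OC)c(OC)c(OC)c2)[C@@H](C(=O)O)C1 | intermediate
8 | (4R,5S)-4-(hydroxymethyl)-5-(3,4,5-trimethoxyphenyl)oxolan-2-one | O=C1O[C@H](c2cc(OC)c(OC)c(OC)c2)[C@@H](CO)C1 | intermediate
9 | 3,4,5-trimethoxybenzyl alcohol | COc1cc(CO)cc(OC)c1OC | starting material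
10 | 3,4,5-trimethoxybenzyl 2,2,2-trichloroacetimidate | COc1cc(COC(=N)C(Cl)(Cl)Cl)cc(OC)c1OC | intermediate
11 | (4R,5S)-4-{[(3,4,5-trimethoxybenzyl)oxy]methyl}-5-(3,4,5-trimethoxyphenyl)oxolan-2-one | O=C1O[C@H](c2cc(OC)c(OC)c(OC)c2)[C@@H](COCc2cc(OC)c(OC)c(OC)c2)C1 | intermediate
12 | (4R,5S)-3-(trifluoroacetyl)-4-{[(3,4,5-trimethoxybenzyl)oxy]methyl}-5-(3,4,5-trimethoxyphenyl)oxolan-2-one (C3 epimers and enol; not isolated) | O=C1O[C@H](c2cc(OC)c(OC)c(OC)c2)[C@@H](COCc2cc(OC)c(OC)c(OC)c2)C1C(=O)C(F)(F)F | intermediate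
13 | (4R,5S)-3-diazo-4-{[(3,4,5-trimethoxybenzyl)oxy]methyl}-5-(3,4,5-trimethoxyphenyl)oxolan-2-one | O=C1O[C@H](c2cc(OC)c(OC)c(OC)c2)[C@@H](COCc2cc(OC)c(OC)c(OC)c2)C1=[N+]=[N-] | intermediate
14 | (3S,3aR,6R,6aS)-3,6-bis(3,4,5-trimethoxyphenyl)tetrahydro-1H,3H-furo[3,4-c]furan-1-one | O=C1O[C@H](c2cc(OC)c(OC)c(OC)c2)[C@H]2CO[C@@H](c3cc(OC)c(OC)c(OC)c3)[C@@H]12 | intermediate
15 | {(2R,3R,4R)-4-[(S)-hydroxy(3,4,5-trimethoxyphenyl)methyl]-2-(3,4,5-trimethoxyphenyl)oxolan-3-yl}methanol | O[C@H](c1cc(OC)c(OC)c(OC)c1)[C@H]2CO[C@@H](c3cc(OC)c(OC)c(OC)c3)[C@H]2CO | intermediate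
16 | (2R,3R,4R)-3-{[(tert-butyldimethylsilyl)oxy]methyl}-4-[(S)-hydroxy(3,4,5-trimethoxyphenyl)methyl]-2-(3,4,5-trimethoxyphenyl)oxolane | O[C@H](c1cc(OC)c(OC)c(OC)c1)[C@H]2CO[C@@H](c3cc(OC)c(OC)c(OC)c3)[C@H]2CO[Si](C)(C)C(C)(C)C | intermediate
17 | (2R,3R,4R)-3-{[(tert-butyldimethylsilyl)oxy]methyl}-4-(3,4,5-trimethoxybenzoyl)-2-(3,4,5-trimethoxyphenyl)oxolane | O=C(c1cc(OC)c(OC)c(OC)c1)[C@H]2CO[C@@H](c3cc(OC)c(OC)c(OC)c3)[C@H]2CO[Si](C)(C)C(C)(C)C | intermediate
18 | (2R,3R,4S)-3-{[(tert-butyldimethylsilyl)oxy]methyl}-4-(3,4,5-trimethoxybenzoyl)-2-(3,4,5-trimethoxyphenyl)oxolane | O=C(c1cc(OC)c(OC)c(OC)c1)[C@@H]2CO[C@@H](c3cc(OC)c(OC)c(OC)c3)[C@H]2CO[Si](C)(C)C(C)(C)C | intermediate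
19 | [(2R,3R,4S)-4-(3,4,5-trimethoxybenzoyl)-2-(3,4,5-trimethoxyphenyl)oxolan-3-yl]methanol | COc1cc(C(=O)[C@@H]2CO[C@@H](c3cc(OC)c(OC)c(OC)c3)[C@H]2CO)cc(OC)c1OC | target

**Count and risks**
Total steps: 13. Longest linear sequence: 12 steps (steps 1–4 and 6–13); step 5 is a one-step side branch.

Steps most likely to fail:

1. Step 8. The carbenoid may be diverted by 1,2-hydride migration to the butenolide or by dimerisation, or the insertion may show poor endo/exo control at the new benzylic centre. The fallback sets out from 8 and returns at 14; it makes the same C2–C3 bond by acyl transfer instead of insertion, so steps 5–7 are not needed. Alcohol 8 is esterified with 3,4,5-trimethoxybenzoyl chloride (pyridine, DMAP cat., CH2Cl2, 0 °C) to the benzoate [(2S,3R)-5-oxo-2-(3,4,5-trimethoxyphenyl)oxolan-3-yl]methyl 3,4,5-trimethoxybenzoate F1. LiN(SiMe3)2 (2.2 equiv, THF, −78 to 0 °C) should then trigger an intramolecular Claisen (Dieckmann-type) O-to-C aroyl shift, and the 3-aroyl-4-(hydroxymethyl) lactone formed should rest as the cis-fused hemiketal (3S,3aR,6aS)-6-hydroxy-3,6-bis(3,4,5-trimethoxyphenyl)tetrahydro-1H,3H-furo[3,4-c]furan-1-one F2. Ionic reduction (Et3SiH, BF3·OEt2, CH2Cl2, −78 to −20 °C) should deliver hydride to the convex face of the bicyclic oxocarbenium ion, which leaves the aryl group endo and gives 14.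

2. Step 6. The acid may cause self-alkylation of the electron-rich imidate, acyl migration of the hydroxymethyl lactone to its ring isomer, or ionisation at the benzylic lactone C–O bond. The fallback sets out from 8 and returns at 11; it is a reductive etherification that uses aldehyde 4 in place of imidate 10. Alcohol 8 is silylated (Me3SiCl, imidazole, CH2Cl2, 0 °C) to the trimethylsilyl ether (4R,5S)-5-(3,4,5-trimethoxyphenyl)-4-{[(trimethylsilyl)oxy]methyl}oxolan-2-one F3. Treatment of F3 with 4, Et3SiH and Me3SiOTf (cat.) in CH2Cl2 at −78 °C should give 11 by reduction of the intermediate oxocarbenium ion.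

3. Step 7. C-trifluoroacetylation of the substituted lactone enolate may be incomplete, or the activated lactone may be cleaved during the transfer, so that little diazo compound forms. The fallback sets out from 11 and returns at 13; it builds the diazo group through the amine. Electrophilic azidation of the potassium enolate of 11 (KN(SiMe3)2, THF, −78 °C; 2,4,6-triisopropylbenzenesulfonyl azide; AcOH quench) should give the azide (4R,5S)-3-azido-4-{[(3,4,5-trimethoxybenzyl)oxy]methyl}-5-(3,4,5-trimethoxyphenyl)oxolan-2-one F4. Staudinger reduction (PPh3, THF/H2O) should give the amine (4R,5S)-3-amino-4-{[(3,4,5-trimethoxybenzyl)oxy]methyl}-5-(3,4,5-trimethoxyphenyl)oxolan-2-one F5, and diazotisation (isoamyl nitrite, AcOH cat., CHCl3, 60 °C) should give 13.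

**Further compounds**
F1 | step 8 | [(2S,3R)-5-oxo-2-(3,4,5-trimethoxyphenyl)oxolan-3-yl]methyl 3,4,5-trimethoxybenzoate | O=C1O[C@H](c2cc(OC)c(OC)c(OC)c2)[C@@H](COC(=O)c2cc(OC)c(OC)c(OC)c2)C1
F2 | step 8 | (3S,3aR,6aS)-6-hydroxy-3,6-bis(3,4,5-trimethoxyphenyl)tetrahydro-1H,3H-furo[3,4-c]furan-1-one | O=C1O[C@H](c2cc(OC)c(OC)c(OC)c2)[C@H]2COC(O)(c3cc(OC)c(OC)c(OC)c3)[C@@H]12
F3 | step 6 | (4R,5S)-5-(3,4,5-trimethoxyphenyl)-4-{[(trimethylsilyl)oxy]methyl}oxolan-2-one | O=C1O[C@H](c2cc(OC)c(OC)c(OC)c2)[C@@H](CO[Si](C)(C)C)C1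
F4 | step 7 | (4R,5S)-3-azido-4-{[(3,4,5-trimethoxybenzyl)oxy]methyl}-5-(3,4,5-trimethoxyphenyl)oxolan-2-one | O=C1O[C@H](c2cc(OC)c(OC)c(OC)c2)[C@@H](COCc2cc(OC)c(OC)c(OC)c2)C1N=[N+]=[N-]
F5 | step 7 | (4R,5S)-3-amino-4-{[(3,4,5-trimethoxybenzyl)oxy]methyl}-5-(3,4,5-trimethoxyphenyl)oxolan-2-one | O=C1O[C@H](c2cc(OC)c(OC)c(OC)c2)[C@@H](COCc2cc(OC)c(OC)c(OC)c2)C1N
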